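**Retrosynthetic overview**

1. Target 27 comes from silyl ether 26; ring C (eleven-membered) is closed last at C14–C1 by Ni/Cr-mediated addition of a C1 vinyl iodide to a C14 aldehyde.
2. The C9–C14 side chain (C11/C12 set by anti-crotylation of acrolein) is joined at C8–C9 by B-alkyl Suzuki coupling to a 1-iodovinyl group on the hydrindenone.
3. Ring A oxygenation: the C15 ketone is moved to C2 by MeLi addition and oxidative 1,3-transposition; C3–OH comes from α'-hydroxylation and C2–OH from hydroxyl-directed reduction.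
4. Key step: iodine-atom-transfer radical cyclisation. The α-keto radical at C16 closes 5-exo onto the proximal allene carbon C7, forming ring B, the C16 and C7 stereocentres and the C8(I)=C19H2 handle in one operation.
5. Quaternary C4 comes from copper-catalysed asymmetric conjugate addition of a homoallenyl Grignard reagent to 3-methylcyclohex-2-enone. Ring order: A (bought), B (radical), C (Ni/Cr).

Labels: trinervitane numbering. Ring A = C1, C2, C3, C4, C16, C15 (C17 methyl on C15, C18 methyl on C4); ring B = C4, C5, C6, C7, C16; ring C = C1, C15, C16, C7, C8(=C19H2), C9, C10, C11(OH), C12(C20 methyl), C13, C14(OH). Target configuration: 2R,3R,4S,7R,11S,12R,14S,16S. CIP letters of intermediates refer to the numbering of each name; the SMILES are authoritative.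

Assumption: penta-3,4-dien-1-ol is taken as a catalogue compound.

**Route**

Step 1
Reactants: 1 penta-3,4-dien-1-ol
Product: 2 5-bromopenta-1,2-diene
Conditions: CBr4, PPh3, CH2Cl2, 0 °C
Reagents that add atoms: carbon tetrabromide, BrC(Br)(Br)Br
Why: Appel bromination of a primary alcohol under neutral conditions leaves the allene untouched.

Step 2
Reactants: 2 5-bromopenta-1,2-diene; 3 3-methylcyclohex-2-en-1-one
Product: 6 (3S)-2-iodo-3-methyl-3-(penta-3,4-dien-1-yl)cyclohexan-1-one, via penta-3,4-dien-1-ylmagnesium bromide 4 (not isolated), via bromomagnesium enolate 5 (not isolated)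
Conditions: Mg, Et2O, rt; then 3, Cu(OTf)2 (3 mol%), (S)-1-(1-hydroxy-4-methylpentan-2-yl)-3-(2,4,6-trimethylphenyl)-4,5-dihydro-1H-imidazol-3-ium hexafluorophosphate (4 mol%; ligand antipode chosen for the S centre), Et2O, 0 °C; then NIS, THF, −78 °C
Reagents that add atoms: N-iodosuccinimide, O=C1CCC(=O)N1I
Why: Copper–NHC-catalysed asymmetric conjugate addition (Alexakis–Mauduit type) of the primary Grignard reagent to the β-methyl enone sets quaternary C4 under ligand control, and the regiodefined magnesium enolate is iodinated in the same flask at C16.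

Step 3
Reactants: 6 (3S)-2-iodo-3-methyl-3-(penta-3,4-dien-1-yl)cyclohexan-1-one
Product: 7 (3R,3aR,7aS)-3-(1-iodoethenyl)-7a-methyloctahydro-4H-inden-4-one
Conditions: Bu3SnSnBu3 (10 mol%), PhH (0.3 M), hν (sunlamp), 80 °C
Reagents that add atoms: none
Why: Proposed new method: the stannyl radical abstracts iodine to give the electrophilic α-keto radical at C16, which closes 5-exo onto the proximal allene carbon C7 (cis ring fusion forced by the three-atom tether; the C8 unit ends cis to the C16–C15 bond through the Beckwith–Houk chair transition state, 1,5-cis rule), and the resulting 1-substituted vinyl radical takes iodine from 6 to carry the chain and leave C8(I)=C19H2; the closest known reactions are Curran iodine-atom-transfer cyclisations of α-iodo carbonyl compounds onto alkenes and alkynes and 5-exo radical closures onto allenes.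

Step 4
Reactants: 7 (3R,3aR,7aS)-3-(1-iodoethenyl)-7a-methyloctahydro-4H-inden-4-one
Product: 8 (3R,3aR,7aR)-3-(1-iodoethenyl)-7a-methyl-1,2,3,3a,7,7a-hexahydro-4H-inden-4-one
Conditions: IBX (2.5 equiv), DMSO/PhF (1:2), 70 °C
Reagents that add atoms: none
Why: Nicolaou IBX dehydrogenation of the ketone can only run towards C1=C2 because the other α-carbon (C16) has a quaternary neighbour, and no stereocentre is touched.

Step 5
Reactants: 8 (3R,3aR,7aR)-3-(1-iodoethenyl)-7a-methyl-1,2,3,3a,7,7a-hexahydro-4H-inden-4-one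
Product: 9 (3R,3aR,7aR)-3-(1-iodoethenyl)-4,7a-dimethyl-2,3,3a,4,7,7a-hexahydro-1H-inden-4-ol (both carbinol epimers)
Conditions: MeLi, CeCl3, THF, −78 °C
Reagents that add atoms: methyllithium, [Li]C
Why: The organocerium reagent adds 1,2 to the C15 carbonyl without conjugate addition, enolisation or iodine–metal exchange and installs the C17 methyl; the new carbinol centre is erased in the next step.

Step 6
Reactants: 9 tertiary allylic alcohol (both epimers)
Product: 10 (1R,3aR,7aR)-1-(1-iodoethenyl)-3a,7-dimethyl-1,2,3,3a,4,7a-hexahydro-5H-inden-5-one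
Conditions: pyridinium chlorochromate ([C5H5NH][CrO3Cl]), NaOAc, 4 Å MS, CH2Cl2, rt
Reagents that add atoms: pyridinium chlorochromate, [O-][Cr](=O)(=O)Cl.c1cc[nH+]cc1
Why: Dauben oxidative 1,3-transposition: the tertiary allylic chromate ester shifts [3,3] to C2 and is oxidised there, putting the C2 carbonyl and the C1=C15 double bond in their final positions.

Step 7
Reactants: 11 prop-2-enal (acrolein)
Product: 12 (3S,4R)-4-methylhexa-1,5-dien-3-ol
Conditions: (3aS,7aS)-1,3-bis[(4-bromophenyl)methyl]-2-[(2E)-but-2-en-1-yl]-2-chlorooctahydro-1H-1,3,2-benzodiazasilole, Sc(OTf)3 (5 mol%), CH2Cl2, 0 °C; then 1 M HCl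
Reagents that add atoms: Leighton (E)-crotylsilane (name as in Conditions), C/C=C/C[Si]1(Cl)N(Cc2ccc(Br)cc2)[C@H]2CCCC[C@@H]2N1Cc1ccc(Br)cc1
Why: Leighton strained-silane crotylation: the (E)-crotyl group is delivered through a closed chair transition state (anti product) to the Re face of the aldehyde under reagent control, setting C11 (S) and C12 (R); the reagent antipode is the one that gives Re-face delivery.

Step 8
Reactants: 12 (3S,4R)-4-methylhexa-1,5-dien-3-ol
Product: 13 tert-butyl(dimethyl){[(3S,4R)-4-methylhexa-1,5-dien-3-yl]oxy}silane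
Conditions: TBSCl, imidazole, DMF, rt
Reagents that add atoms: tert-butyldimethylsilyl chloride, CC(C)(C)[Si](C)(C)Cl
Why: Standard silylation of the secondary alcohol; the allylic silyl ether then differentiates the two vinyl groups.

Step 9
Reactants: 13 tert-butyl(dimethyl){[(3S,4R)-4-methylhexa-1,5-dien-3-yl]oxy}silane
Product: 15 (3R,4S)-4-{[tert-butyl(dimethyl)silyl]oxy}-3-methylhex-5-en-1-ol, via B-alkyl-9-BBN adduct 14 (not isolated)
Conditions: 9-BBN (1.05 equiv), THF, 0 °C → rt; then NaOH, H2O2, 0 °C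
Reagents that add atoms: hydrogen peroxide, OO
Why: Anti-Markovnikov hydroboration–oxidation; 9-BBN reacts preferentially at the C13=C14 vinyl group because the C9=C10 vinyl group is deactivated inductively and sterically by the allylic silyloxy group.

Step 10
Reactants: 15 (3R,4S)-4-{[tert-butyl(dimethyl)silyl]oxy}-3-methylhex-5-en-1-ol
Product: 16 tert-butyl(dimethyl){[(3S,4R)-4-methyl-6-[(triethylsilyl)oxy]hex-1-en-3-yl]oxy}silane
Conditions: TESCl, imidazole, CH2Cl2, 0 °C
Reagents that add atoms: chlorotriethylsilane, CC[Si](Cl)(CC)CC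
Why: Silylation of the primary alcohol gives a triethylsilyl ether that later serves as a masked C14 aldehyde.

Step 11
Reactants: 16 bis-silyl ether; 10 (1R,3aR,7aR)-1-(1-iodoethenyl)-3a,7-dimethyl-1,2,3,3a,4,7a-hexahydro-5H-inden-5-one
Product: 18 enone carrying the full C8–C14 side chain, via B-alkyl-9-BBN adduct 17 (not isolated)
Conditions: 16, 9-BBN, THF, rt; then 10, Pd(dppf)Cl2 (5 mol%), AsPh3, Cs2CO3, DMF/H2O, rt
Reagents that add atoms: none
Why: B-alkyl Suzuki–Miyaura coupling of the primary alkylborane with the 1-iodovinyl group forms C8–C9 and keeps the 1,1-disubstituted alkene; no stereocentre is affected.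

Step 12
Reactants: 18 enone carrying the side chain
Product: 20 α'-hydroxy enone (3-OH cis to the C18 methyl), via lithium dienolate 19 (not isolated)
Conditions: LiN(i-Pr)2, THF, −78 °C; then 2-(phenylsulfonyl)-3-phenyloxaziridine, −78 °C
Reagents that add atoms: 2-(phenylsulfonyl)-3-phenyloxaziridine, O=S(=O)(c1ccccc1)N1OC1c1ccccc1
Why: Kinetic α'-deprotonation of the β-methyl enone (as with isophorone) and Davis hydroxylation; the oxidant enters C3 from the convex β-face because the α-face is covered by the pseudo-axial C7 of the cis-fused cyclopentane, giving 3-OH cis to C18.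

Step 13
Reactants: 20 α'-hydroxy enone
Product: 21 α-iodo enone (iodine on C1)
Conditions: I2, pyridine, CH2Cl2, rt
Reagents that add atoms: iodine, II
Why: Johnson α-iodination of the enone (pyridine conjugate addition, iodination of the enolate, elimination) places iodine on C1.

Step 14
Reactants: 21 α-iodo enone
Product: 22 trans-2,3-diol
Conditions: Me4NBH(OAc)3, MeCN/AcOH, −30 °C
Reagents that add atoms: none
Why: Evans–Saksena hydroxyl-directed reduction: the C3 hydroxyl binds boron and delivers hydride to the same (β) face of the C2 carbonyl, giving the trans-diol with 2-OH on the α-face.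

Step 15
Reactants: 22 trans-2,3-diol
Product: 23 2,3-diacetate
Conditions: Ac2O, DMAP, Et3N, CH2Cl2, rt
Reagents that add atoms: acetic anhydride, CC(=O)OC(C)=O
Why: DMAP-catalysed acetylation of both secondary alcohols while C11 and C14 are still silylated.

Step 16
Reactants: 23 2,3-diacetate
Product: 24 C14 aldehyde
Conditions: (COCl)2, DMSO, CH2Cl2, −78 → −30 °C; then Et3N
Reagents that add atoms: none
Why: Under Swern conditions a primary triethylsilyl ether is converted directly into the aldehyde (chlorosulfonium attack on the ether oxygen, loss of Et3SiCl), while the secondary TBS ether, the acetates and the vinyl iodide are inert.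

Step 17
Reactants: 24 C14 aldehyde
Product: 26 (2R,3R,4S,7R,11S,12R,14S,16S)-11-{[tert-butyl(dimethyl)silyl]oxy}-14-hydroxytrinervita-1(15),8(19)-diene-2,3-diyl diacetate, via alkenylchromium dichloride 25 (not isolated)
Conditions: CrCl2 (10 equiv), NiCl2 (2 mol%), DMSO/THF (3:1), rt, 0.002 M, slow addition
Reagents that add atoms: none
Why: Nozaki–Hiyama–Kishi macrocyclisation: zerovalent nickel inserts into the C1–I bond, transmetallation gives the alkenylchromium species and this adds to the C14 aldehyde to close ring C; the tether holds C13 on the α-face and the bulky O–Cr unit is expected to sit on the open β-face, away from the C17 methyl and the C2 acetate, which gives 14S.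

Step 18
Reactants: 26 macrocyclic silyl ether
Product: 27 (2R,3R,4S,7R,11S,12R,14S,16S)-11,14-dihydroxytrinervita-1(15),8(19)-diene-2,3-diyl diacetate (CNP0114864.2)
Conditions: HF·pyridine, pyridine, THF, 0 °C → rt
Reagents that add atoms: none
Why: Fluoride cleaves the last silyl ether in a mildly acidic medium that does not cause acetyl migration, giving the target.

**Compound list**

1 | penta-3,4-dien-1-ol | C=C=CCCO | starting material
2 | 5-bromopenta-1,2-diene | C=C=CCCBr | intermediate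
3 | 3-methylcyclohex-2-en-1-one | CC1=CC(=O)CCC1 | starting material
4 | penta-3,4-dien-1-ylmagnesium bromide | C=C=CCC[Mg]Br | intermediate (not isolated)
5 | bromomagnesium (3S)-3-methyl-3-(penta-3,4-dien-1-yl)cyclohex-1-en-1-olate | C=C=CCC[C@]1(C)CCCC(O[Mg]Br)=C1 | intermediate (not isolated)
6 | (3S)-2-iodo-3-methyl-3-(penta-3,4-dien-1-yl)cyclohexan-1-one (both C2 epimers) | C=C=CCC[C@]1(C)CCCC(=O)C1I | intermediate
7 | (3R,3aR,7aS)-3-(1-iodoethenyl)-7a-methyloctahydro-4H-inden-4-one (cis-fused) | C=C(I)[C@@H]1CC[C@]2(C)CCCC(=O)[C@H]12 | intermediate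
8 | (3R,3aR,7aR)-3-(1-iodoethenyl)-7a-methyl-1,2,3,3a,7,7a-hexahydro-4H-inden-4-one | C=C(I)[C@@H]1CC[C@]2(C)CC=CC(=O)[C@H]12 | intermediate
9 | (3R,3aR,7aR)-3-(1-iodoethenyl)-4,7a-dimethyl-2,3,3a,4,7,7a-hexahydro-1H-inden-4-ol (both C4 epimers) | C=C(I)[C@@H]1CC[C@]2(C)CC=CC(C)(O)[C@H]12 | intermediate
10 | (1R,3aR,7aR)-1-(1-iodoethenyl)-3a,7-dimethyl-1,2,3,3a,4,7a-hexahydro-5H-inden-5-one | C=C(I)[C@@H]1CC[C@]2(C)CC(=O)C=C(C)[C@H]12 | intermediate
11 | prop-2-enal (acrolein) | C=CC=O | starting material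
12 | (3S,4R)-4-methylhexa-1,5-dien-3-ol | C=C[C@H](O)[C@H](C)C=C | intermediate
13 | tert-butyl(dimethyl){[(3S,4R)-4-methylhexa-1,5-dien-3-yl]oxy}silane | C=C[C@H](O[Si](C)(C)C(C)(C)C)[C@H](C)C=C | intermediate
14 | 9-[(3R,4S)-4-{[tert-butyl(dimethyl)silyl]oxy}-3-methylhex-5-en-1-yl]-9-borabicyclo[3.3.1]nonane | C=C[C@H](O[Si](C)(C)C(C)(C)C)[C@H](C)CCB1C2CCCC1CCC2 | intermediate (not isolated)
15 | (3R,4S)-4-{[tert-butyl(dimethyl)silyl]oxy}-3-methylhex-5-en-1-ol | C=C[C@H](O[Si](C)(C)C(C)(C)C)[C@H](C)CCO | intermediate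
16 | tert-butyl(dimethyl){[(3S,4R)-4-methyl-6-[(triethylsilyl)oxy]hex-1-en-3-yl]oxy}silane | C=C[C@H](O[Si](C)(C)C(C)(C)C)[C@H](C)CCO[Si](CC)(CC)CC | intermediate
17 | 9-[(3S,4R)-3-{[tert-butyl(dimethyl)silyl]oxy}-4-methyl-6-[(triethylsilyl)oxy]hexyl]-9-borabicyclo[3.3.1]nonane | C1CC2CCCC(C1)B2CC[C@H](O[Si](C)(C)C(C)(C)C)[C@H](C)CCO[Si](CC)(CC)CC | intermediate (not isolated)
18 | (1R,3aR,7aR)-1-[(5S,6R)-5-{[tert-butyl(dimethyl)silyl]oxy}-6-methyl-8-[(triethylsilyl)oxy]oct-1-en-2-yl]-3a,7-dimethyl-1,2,3,3a,4,7a-hexahydro-5H-inden-5-one | C=C(CC[C@H](O[Si](C)(C)C(C)(C)C)[C@H](C)CCO[Si](CC)(CC)CC)[C@@H]1CC[C@]2(C)CC(=O)C=C(C)[C@H]12 | intermediate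
19 | lithium dienolate of 18 (O–Li on C2; C2=C3 and C1=C15 double bonds) | C=C(CC[C@H](O[Si](C)(C)C(C)(C)C)[C@H](C)CCO[Si](CC)(CC)CC)[C@@H]1CC[C@]2(C)C=C(O[Li])C=C(C)[C@H]12 | intermediate (not isolated)
20 | (1R,3aS,4R,7aS)-1-[(5S,6R)-5-{[tert-butyl(dimethyl)silyl]oxy}-6-methyl-8-[(triethylsilyl)oxy]oct-1-en-2-yl]-4-hydroxy-3a,7-dimethyl-1,2,3,3a,4,7a-hexahydro-5H-inden-5-one | C=C(CC[C@H](O[Si](C)(C)C(C)(C)C)[C@H](C)CCO[Si](CC)(CC)CC)[C@@H]1CC[C@]2(C)[C@@H](O)C(=O)C=C(C)[C@H]12 | intermediate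
21 | (1R,3aS,4R,7aR)-1-[(5S,6R)-5-{[tert-butyl(dimethyl)silyl]oxy}-6-methyl-8-[(triethylsilyl)oxy]oct-1-en-2-yl]-4-hydroxy-6-iodo-3a,7-dimethyl-1,2,3,3a,4,7a-hexahydro-5H-inden-5-one | C=C(CC[C@H](O[Si](C)(C)C(C)(C)C)[C@H](C)CCO[Si](CC)(CC)CC)[C@@H]1CC[C@]2(C)[C@@H](O)C(=O)C(I)=C(C)[C@H]12 | intermediate
22 | (1R,3aS,4R,5S,7aR)-1-[(5S,6R)-5-{[tert-butyl(dimethyl)silyl]oxy}-6-methyl-8-[(triethylsilyl)oxy]oct-1-en-2-yl]-6-iodo-3a,7-dimethyl-2,3,3a,4,5,7a-hexahydro-1H-indene-4,5-diol (trans-diol) | C=C(CC[C@H](O[Si](C)(C)C(C)(C)C)[C@H](C)CCO[Si](CC)(CC)CC)[C@@H]1CC[C@]2(C)[C@@H](O)[C@H](O)C(I)=C(C)[C@H]12 | intermediate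
23 | (1R,3aS,4R,5S,7aR)-1-[(5S,6R)-5-{[tert-butyl(dimethyl)silyl]oxy}-6-methyl-8-[(triethylsilyl)oxy]oct-1-en-2-yl]-6-iodo-3a,7-dimethyl-2,3,3a,4,5,7a-hexahydro-1H-indene-4,5-diyl diacetate | C=C(CC[C@H](O[Si](C)(C)C(C)(C)C)[C@H](C)CCO[Si](CC)(CC)CC)[C@@H]1CC[C@]2(C)[C@@H](OC(C)=O)[C@H](OC(C)=O)C(I)=C(C)[C@H]12 | intermediate
24 | (1R,3aS,4R,5S,7aR)-1-[(5S,6R)-5-{[tert-butyl(dimethyl)silyl]oxy}-6-methyl-8-oxooct-1-en-2-yl]-6-iodo-3a,7-dimethyl-2,3,3a,4,5,7a-hexahydro-1H-indene-4,5-diyl diacetate | C=C(CC[C@H](O[Si](C)(C)C(C)(C)C)[C@H](C)CC=O)[C@@H]1CC[C@]2(C)[C@@H](OC(C)=O)[C@H](OC(C)=O)C(I)=C(C)[C@H]12 | intermediate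
25 | alkenylchromium dichloride from 24 (CrCl2 on C1 in place of iodine) | C=C(CC[C@H](O[Si](C)(C)C(C)(C)C)[C@H](C)CC=O)[C@@H]1CC[C@]2(C)[C@@H](OC(C)=O)[C@H](OC(C)=O)C([Cr](Cl)Cl)=C(C)[C@H]12 | intermediate (not isolated)
26 | (2R,3R,4S,7R,11S,12R,14S,16S)-11-{[tert-butyl(dimethyl)silyl]oxy}-14-hydroxytrinervita-1(15),8(19)-diene-2,3-diyl diacetate | C=C1CC[C@H](O[Si](C)(C)C(C)(C)C)[C@H](C)C[C@H](O)C2=C(C)[C@@H]3[C@H]1CC[C@]3(C)[C@@H](OC(C)=O)[C@@H]2OC(C)=O | intermediate
27 | (2R,3R,4S,7R,11S,12R,14S,16S)-11,14-dihydroxytrinervita-1(15),8(19)-diene-2,3-diyl diacetate (CNP0114864.2) | C=C1CC[C@H](O)[C@H](C)C[C@H](O)C2=C(C)[C@@H]3[C@H]1CC[C@]3(C)[C@@H](OC(C)=O)[C@@H]2OC(C)=O | target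

**Step count and risks**

Total steps: 18. Longest linear sequence: 14 (steps 1–6 and 11–18; the side-chain branch is steps 7–10).

Most likely to fail, first: step 3. The α-keto radical may attack the central allene carbon (6-endo, allyl radical) instead of C7, the C7 epimer may form, or the vinyl radical may abstract hydrogen internally before iodine transfer. The fallback sets out from the magnesium enolate 5 and comes back at 7. The conjugate addition of step 2 is quenched with Me3SiCl/Et3N instead of NIS to give the trimethylsilyl enol ether F1. This is closed by a polar, non-radical route: Ph3PAuNTf2 (5 mol%) and NIS in CH2Cl2 at 0 °C. Gold activates the allene, the enol ether carbon C16 attacks C7 in the 5-exo mode, and the C8–Au bond is cleaved by NIS to give 7.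

Second: step 17. Oxidative addition to the tetrasubstituted vinyl iodide is slow, and the C14 configuration rests on a conformational argument only. The fallback sets out from 24 and comes back at 26. If the Ni/Cr closure gives mainly the 14R alcohol F2, it is oxidised with Dess–Martin periodinane to the macrocyclic C14 ketone F3. This is reduced under reagent control with 2-methyl-CBS-oxazaborolidine (antipode chosen for 14S) and BH3·SMe2 at −40 °C to give 26, so the stereocentre is set by the catalyst and not by the ring closure.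

Third: step 14. Hydride delivery to the β-face of C2 passes the pseudo-axial C18 methyl, so the cis-diol may dominate. The fallback sets out from 21 and comes back at 23. Undirected Luche reduction (NaBH4, CeCl3·7H2O, MeOH, −78 °C) from the open α-face gives the cis-diol F4. A Mitsunobu reaction (PPh3, DIAD, AcOH) at the allylic C2 carbinol, which is less hindered than the neopentyl-type C3 carbinol, inverts it and installs the acetate, giving the hydroxy acetate F5. Acetylation (Ac2O, DMAP) of the C3 hydroxyl gives 23.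

**Further compounds**

F1 | step 3 | trimethyl{[(3S)-3-methyl-3-(penta-3,4-dien-1-yl)cyclohex-1-en-1-yl]oxy}silane | C=C=CCC[C@]1(C)CCCC(O[Si](C)(C)C)=C1
F2 | step 17 | (2R,3R,4S,7R,11S,12R,14R,16S)-11-{[tert-butyl(dimethyl)silyl]oxy}-14-hydroxytrinervita-1(15),8(19)-diene-2,3-diyl diacetate | C=C1CC[C@H](O[Si](C)(C)C(C)(C)C)[C@H](C)C[C@@H](O)C2=C(C)[C@@H]3[C@H]1CC[C@]3(C)[C@@H](OC(C)=O)[C@@H]2OC(C)=O
F3 | step 17 | (2R,3R,4S,7R,11S,12R,16S)-11-{[tert-butyl(dimethyl)silyl]oxy}-14-oxotrinervita-1(15),8(19)-diene-2,3-diyl diacetate | C=C1CC[C@H](O[Si](C)(C)C(C)(C)C)[C@H](C)CC(=O)C2=C(C)[C@@H]3[C@H]1CC[C@]3(C)[C@@H](OC(C)=O)[C@@H]2OC(C)=O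
F4 | step 14 | (1R,3aS,4R,5R,7aR)-1-[(5S,6R)-5-{[tert-butyl(dimethyl)silyl]oxy}-6-methyl-8-[(triethylsilyl)oxy]oct-1-en-2-yl]-6-iodo-3a,7-dimethyl-2,3,3a,4,5,7a-hexahydro-1H-indene-4,5-diol (cis-diol) | C=C(CC[C@H](O[Si](C)(C)C(C)(C)C)[C@H](C)CCO[Si](CC)(CC)CC)[C@@H]1CC[C@]2(C)[C@@H](O)[C@@H](O)C(I)=C(C)[C@H]12
F5 | step 14 | (1R,3aS,4R,5S,7aR)-1-[(5S,6R)-5-{[tert-butyl(dimethyl)silyl]oxy}-6-methyl-8-[(triethylsilyl)oxy]oct-1-en-2-yl]-4-hydroxy-6-iodo-3a,7-dimethyl-2,3,3a,4,5,7a-hexahydro-1H-inden-5-yl acetate | C=C(CC[C@H](O[Si](C)(C)C(C)(C)C)[C@H](C)CCO[Si](CC)(CC)CC)[C@@H]1CC[C@]2(C)[C@@H](O)[C@H](OC(C)=O)C(I)=C(C)[C@H]12
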